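## Structural features

The target 19 is a flavanone: benzo ring A is fused to the dihydropyranone ring C (O1, C2, C3, C4=O, C4a, C8a), C2 carries the 4-hydroxyphenyl ring B, and C5 and C7 carry free hydroxyls. C6 of ring A, the carbon between the two hydroxyl-bearing carbons, is bonded to C2 of an N-methylpiperidine. Ring A is therefore a fully substituted phloroglucinol with one C-acyl bond (C4a–C4) and one C-aminoalkyl bond (C6–C2(pip)) meta to each other. There are two stereocentres, C2 of ring C and C2 of the piperidine, both S. They do not stand next to each other (ring A lies between them), so neither can direct the other and each needs its own control element. Three features are fragile: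
- the C2–O1 bond of the β-aryloxy ketone opens to the chalcone under base, which would scramble C2 and, if both oxygens flanking the acyl carbon were free, exchange 6- for 8-substitution;
- the C2(pip)–N bond is a benzylic amine on a trioxygenated ring and can ionise to a quinone-methide-like cation in acid or heat, or be hydrogenolysed;
- the phloroglucinol is easily oxidised and C-alkylated.

The real difficulty is control, not carbon count: telling the three ring A oxygens apart so that ring C closes on the oxygen para to the piperidine carbon, and creating the piperidine stereocentre on a hindered, electron-rich, di-ortho-substituted benzylic carbon without later epimerisation. The key step uses the fact that C2(pip) is at once benzylic to ring A, α to N, and the start of the chain C3–C6 that returns to the same N. In a 2,4,6-trioxygenated benzaldehyde this carbon is the formyl carbon, flanked by two equivalent oxygens (later O5 and O7) and para to the unique oxygen (later O1), so its sulfinyl imine can accept C3–C6 as a nucleophile and then close N–C6.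

## Logic of the disconnections

19 to 18. The three O–CH2Ph bonds are cut last in the forward direction. All phenols stay masked until the end, so base-promoted ring opening and phenol oxidation are avoided in every earlier step. The forward step must cleave aryl benzyl ethers without touching C2(pip)–N, C2–O1 or the ketone.

18 to 16 and 17. The C2–C1' bond between ring C and ring B is cut. This removes ring B and the flavanone stereocentre together, leaving a flat 16. The forward step must add the aryl group to one face of C2=C3 under catalyst control, since the piperidine centre is too far away to help, and must tolerate a basic nitrogen.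

16 to 14 (through 15). O1–C2 and C2–C3 are cut, which takes out the single carbon C2. The simplification is that ring C becomes an acetyl group next to a phenol. The forward step needs the oxygen para to the piperidine carbon to be the only free one, so that closure can only give 6-substitution.

14 to 11 (through 12 and 13). The ring-to-acetyl bond (the later C4a–C4) is cut. The two open ring positions of 11 are equivalent, so there is no regiochemical question. The forward step must acylate carbon without removing or migrating the benzyl groups and without ionising the benzylic amine.

11 to 10. The N–CH3 bond is cut. The forward step must methylate nitrogen in the presence of a free, very electron-rich phenol.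

10 to 9. The N–S bond and the O–CH2OCH3 bond are cut together, so one acid treatment releases the amine and exactly the para oxygen. The forward step must be mild enough to leave the benzylic C–N bond configurationally intact.

9 to 5 and 7 (through 8). C2(pip)–C3(pip) and N–C6(pip) are cut, which removes the piperidine ring and its stereocentre in one move and leads back to an aldehyde-derived imine and a four-carbon reagent with opposite reactivity at its two ends. The forward step must add to one imine face under control of sulfur and then alkylate nitrogen within the same molecule.

7 to 6, and 5 to 3 and 4. The C–Mg bond and the C=N bond are cut. Magnesium must insert at bromine only, and the condensation must give the E imine without touching sulfur.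

3 to 2 to 1. The two ortho O–benzyl bonds and then the para O–acetal bond are cut. The differentiation rests on 1 itself: its two ortho hydroxyls are hydrogen-bonded to the formyl group and react last, so the para oxygen can be capped first with an acid-labile group. The forward steps must stop cleanly at mono-alkylation in step 1.

## Other disconnections considered

Alternative 1: The cut is through both bonds that join ring C to ring A, C8a–O1 and C4a–C4. In the forward direction CsF would unmask the C4a–C8a aryne from the silyl triflate A1. The carboxylate of cinnamic acid A2 would add to C8a, the aryne carbon remote from the C5 benzyloxy group, and the aryl anion at C4a would take the acyl group, giving the 2'-hydroxychalcone A3. No ring closes and no stereocentre is formed.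
- In favour: the ketone and the free phenol appear in one fluoride-mediated step with no Lewis acid. On that point it is better than step 8 of the chosen plan. The regiochemistry is set correctly by the alkoxy group next to the aryne.
- Against: A1 is a hexasubstituted benzene that must already hold the piperidine stereocentre and the differentiated oxygens, so it needs everything up to a compound like 10 plus bromination, silyl migration and triflation. Acyl transfer in a crowded aryne adduct would compete with simple O-arylation. A3 would still need an enantioselective oxa-Michael closure, which is less secure than the arylation of step 10.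
- Comparison: the protecting-group pattern is the same in both plans. Mechanistically the alternative avoids acid at the acylation stage. It sets no stereocentre and would be about three steps longer.

Alternative 2: The cut removes three carbon–carbon bonds of ring A (C6–C7, C7–C8 and C4a–C5), so ring A is built, not bought. In the forward direction cyclobutenone A4 and siloxyalkyne A5 would be heated: four-electron ring opening to a vinylketene, [2+2] addition of the ynol ether, a second ring opening and a six-electron electrocyclisation would give phenol A6.
- In favour: the piperidine centre would come from (S)-pipecolic acid, so no auxiliary and no facial selectivity question arise. On that point it is better than the chosen plan. The three oxygens emerge differentiated from the ring-forming event, which equals or betters steps 1 and 2. The conditions are neutral.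
- Against: A5 needs an ester-to-ynolate homologation with strong base next to the α-amino stereocentre, which puts that centre at risk. A4 and A5 are each several steps from commercial material. A6 has benzyl on the future O1 and a free hydroxyl at C7, the reverse of what ring C closure needs, so protecting groups must be exchanged. The carbamate must later be reduced to N-methyl with a hydride.
- Comparison: the alternative is more convergent for ring A and mechanistically clean, but would be roughly three to four steps longer and uses less accessible reagents.

Alternative 3: The cut is the N–C2(pip) bond alone. In the forward direction a chiral phosphoric acid would protonate styrene A7 at the carbon remote from the ring, giving an ortho-quinone methide bound to the chiral anion. The carbamate nitrogen would add to the exocyclic carbon and close the piperidine to A8.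
- In favour: the chiral controller is catalytic, which is better than a stoichiometric auxiliary. The carbamate already contains the carbon of the N-methyl group. A7 could come from an aldehyde of the same family as 3 by Wittig olefination.
- Against: the step makes the stereocentre by the very ionisation that threatens it. A8 has two free ortho hydroxyls and could reopen to the quinone methide under the same acid, so the configuration would rest on kinetic control only. Free ortho hydroxyls with a protected para oxygen is the wrong pattern for ring C, so further protection steps are needed. LiAlH4 is needed before the ketone can be introduced.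
- Comparison: both plans make ring and stereocentre in one step, so they are equal there. The chosen plan forms two bonds, not one, and its product is configurationally secure while the oxygens are protected. The step count would be equal or one to two steps higher for the alternative.

Key step: step 5

Assumption: the closed, sulfinyl-bound transition state is taken to govern addition to the 2,6-dibenzyloxy aldimine as it does for simpler aryl aldimines (R at sulfur, Si-face delivery, S at carbon). The key-step precursor 5 and product 9 were checked for ring size, substituents and descriptors and are used unchanged.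

## Route

Step 1
Reactants: 1 2,4,6-trihydroxybenzaldehyde
Product: 2 2,6-dihydroxy-4-(methoxymethoxy)benzaldehyde
Conditions: MOMCl (1.05 equiv; made from CH2(OMe)2, AcCl, cat. ZnBr2 in toluene), iPr2NEt, THF, 0 °C
Reagents that add atoms: chloromethyl methyl ether, COCCl
Why: Williamson-type O-alkylation under kinetic control; the para hydroxyl is the most acidic and the only one not held in a hydrogen bond to the formyl oxygen, so one equivalent should react there first, and making the chloromethyl ether in the flask avoids handling the neat carcinogen.

Step 2
Reactants: 2 2,6-dihydroxy-4-(methoxymethoxy)benzaldehyde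
Product: 3 2,6-bis(benzyloxy)-4-(methoxymethoxy)benzaldehyde
Conditions: BnBr (2.5 equiv), K2CO3, cat. Bu4NI, DMF, 60 °C
Reagents that add atoms: benzyl bromide, BrCc1ccccc1
Why: Williamson etherification; warming in DMF breaks the two hydrogen bonds to the formyl oxygen, and the acetal and the aldehyde are inert to carbonate.

Step 3
Reactants: 3 2,6-bis(benzyloxy)-4-(methoxymethoxy)benzaldehyde; 4 (R)-2-methylpropane-2-sulfinamide
Product: 5 (R,E)-N-[2,6-bis(benzyloxy)-4-(methoxymethoxy)benzylidene]-2-methylpropane-2-sulfinamide
Conditions: Ti(OEt)4 (2 equiv), THF, 65 °C
Reagents that add atoms: none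
Why: Lewis-acid-mediated condensation of an aldehyde with a primary sulfinamide; Ti(OEt)4 activates the hindered, electron-rich carbonyl and takes up the water, the E imine forms because the aryl group avoids the sulfinyl group, and the sulfur stereocentre is not touched.

Step 4
Reactants: 6 1-bromo-4-chlorobutane
Product: 7 4-chlorobutylmagnesium bromide
Conditions: Mg turnings (cat. BrCH2CH2Br), Et2O, 0 °C to rt, titrated before use
Reagents that add atoms: magnesium, [Mg]
Why: Grignard formation by insertion of magnesium into the weaker C–Br bond; keeping the solution cold and using it promptly should preserve the primary chloride against Wurtz coupling and four-membered ring closure.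

Step 5
Reactants: 5 (R,E)-N-[2,6-bis(benzyloxy)-4-(methoxymethoxy)benzylidene]-2-methylpropane-2-sulfinamide; 7 4-chlorobutylmagnesium bromide
Product: 9 (2S)-2-[2,6-bis(benzyloxy)-4-(methoxymethoxy)phenyl]-1-[(R)-tert-butylsulfinyl]piperidine, via open-chain 5-chloropentyl sulfinamide magnesium salt 8 (not isolated)
Conditions: 7 (2.5 equiv, Et2O), toluene, −48 to 0 °C; then KN(SiMe3)2 (2 equiv, THF), 0 °C to rt; H2O quench
Reagents that add atoms: none
Why: The C–Mg bond of 7 adds to the C=N bond of 5 through a closed six-membered chair in which magnesium is bound to the sulfinyl oxygen, the tert-butyl group is equatorial and the aryl group of the E imine points away from sulfur, so the chain is delivered to the Si face and C2(pip)–C3(pip) forms with S configuration at carbon. The closest known reaction type is the chelate-controlled addition of Grignard reagents to N-tert-butanesulfinyl aldimines in non-coordinating solvents, run in tandem with N-alkylation by a halide carried on the nucleophile, as used for 2-substituted pyrrolidines and piperidines. KN(SiMe3)2 then exchanges the bromomagnesium sulfinamide 8 for the more nucleophilic potassium salt, whose nitrogen displaces the primary chloride in a 6-exo-tet SN2 closure that forms N–C6(pip) and the piperidine ring. The single new stereocentre is controlled by the sulfur stereocentre of the auxiliary alone, since the aldehyde part is achiral. Facial selectivity needs magnesium to stay on the sulfinyl oxygen, which toluene with only the ether of the reagent solution should secure; the ortho benzyloxy oxygens are the one substrate feature that could compete. Chemoselectivity for 1,2-addition over displacement of an ortho alkoxy group follows from the strong activation of C=N by the sulfinyl group, and the alkyl chloride is inert to the Grignard carbon at these temperatures. N-alkylation is preferred over O-alkylation of the ambident sulfinamide anion by ring size (six-membered through N, eight-membered through O), and neither base is strong enough to remove the benzylic C2–H, so the new centre is not scrambled.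

Step 6
Reactants: 9 (2S)-2-[2,6-bis(benzyloxy)-4-(methoxymethoxy)phenyl]-1-[(R)-tert-butylsulfinyl]piperidine
Product: 10 3,5-bis(benzyloxy)-4-[(2S)-piperidin-2-yl]phenol
Conditions: HCl (4 M in dioxane, 6 equiv), MeOH, 0 °C to rt; NaHCO3 work-up
Reagents that add atoms: none
Why: Acidolysis; methanol attacks the protonated sulfinamide at sulfur and the acetal leaves through an oxocarbenium ion, while aryl benzyl ethers are stable. Low temperature and short contact limit reversible C2(pip)–N heterolysis, which is also slowed because the two ortho substituents keep the benzylic carbon out of the ring plane.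

Step 7
Reactants: 10 3,5-bis(benzyloxy)-4-[(2S)-piperidin-2-yl]phenol
Product: 11 3,5-bis(benzyloxy)-4-[(2S)-1-methylpiperidin-2-yl]phenol
Conditions: CH2O (37% aq., 1.2 equiv), NaBH(OAc)3 (2 equiv), AcOH (1 equiv), THF, 0 °C to rt
Reagents that add atoms: formaldehyde, C=O
Why: Reductive amination; the iminium ion from the secondary amine and formaldehyde should be reduced faster than it can attack a phenol ring, and no ring closure onto the arene is possible because both positions ortho to the benzylic carbon are substituted. This one step replaces a carbamate formation and a LiAlH4 reduction.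

Step 8
Reactants: 11 3,5-bis(benzyloxy)-4-[(2S)-1-methylpiperidin-2-yl]phenol
Product: 14 1-[2,4-bis(benzyloxy)-6-hydroxy-3-[(2S)-1-methylpiperidin-2-yl]phenyl]ethan-1-one, via aryl acetate 12 (not isolated), via difluoroboron chelate 13 (not isolated)
Conditions: Ac2O (3 equiv), BF3·OEt2 (5 equiv), CH2Cl2, 0 °C to rt; then NaOAc, aq. MeOH, 50 °C
Reagents that add atoms: acetic anhydride, CC(=O)OC(C)=O
Why: Friedel–Crafts acylation in its Fries form; the phenol is O-acetylated, BF3 moves the acyl group to the ortho carbon (activated by one ortho and one para benzyloxy group) and the ketone is held as its difluoroboron chelate, which prevents a second acylation. The two open ring positions are equivalent, so only one ketone can form, and the excess BF3 covers the amine.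

Step 9
Reactants: 14 1-[2,4-bis(benzyloxy)-6-hydroxy-3-[(2S)-1-methylpiperidin-2-yl]phenyl]ethan-1-one
Product: 16 5,7-bis(benzyloxy)-6-[(2S)-1-methylpiperidin-2-yl]-4H-chromen-4-one, via dimethylamino enone 15 (not isolated)
Conditions: Me2NCH(OMe)2 (3 equiv), toluene, 90 °C; then HCl (2 M in MeOH), CH2Cl2, rt; NaHCO3 work-up
Reagents that add atoms: N,N-dimethylformamide dimethyl acetal, COC(OC)N(C)C
Why: Enaminone formation at the methyl ketone with the amide acetal, then acid-induced conjugate addition of the only free phenol and loss of dimethylamine (standard chromone synthesis). Because both oxygens next to the piperidine carbon are benzylated, the pyranone can close only through the para oxygen, which fixes 6-substitution.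

Step 10
Reactants: 16 5,7-bis(benzyloxy)-6-[(2S)-1-methylpiperidin-2-yl]-4H-chromen-4-one; 17 [4-(benzyloxy)phenyl]boronic acid
Product: 18 (2S)-5,7-bis(benzyloxy)-2-[4-(benzyloxy)phenyl]-6-[(2S)-1-methylpiperidin-2-yl]-2,3-dihydro-4H-chromen-4-one
Conditions: Pd(OCOCF3)2 (10 mol %), (R)-4-tert-butyl-2-(pyridin-2-yl)-4,5-dihydrooxazole (12 mol %), NH4PF6 (30 mol %), CF3CO2H (1.0 equiv), H2O (5 equiv), 17 (2 equiv), ClCH2CH2Cl, 60 °C; NaHCO3 work-up
Reagents that add atoms: none
Why: Asymmetric conjugate addition of an arylboronic acid to a chromone catalysed by divalent palladium; transmetalation gives a cationic aryl–palladium pyridine-oxazoline complex, C2=C3 inserts and water protonates the enolate, so the tert-butyl group of the ligand selects the enone face and sets C2. The R ligand is chosen by analogy with the sense known for cyclic enones and is to be confirmed on a model chromone; the distant piperidine centre makes the two C2 epimers diastereomers, and CF3CO2H keeps the amine off the metal.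

Step 11
Reactants: 18 (2S)-5,7-bis(benzyloxy)-2-[4-(benzyloxy)phenyl]-6-[(2S)-1-methylpiperidin-2-yl]-2,3-dihydro-4H-chromen-4-one
Product: 19 (2S)-5,7-dihydroxy-2-(4-hydroxyphenyl)-6-[(2S)-1-methylpiperidin-2-yl]-2,3-dihydro-4H-chromen-4-one
Conditions: H2 (1 atm), 10% Pd/C, EtOAc–MeOH (1:1), rt, stopped after uptake of 3 equiv
Reagents that add atoms: none
Why: Hydrogenolysis of three aryl benzyl ethers under neutral conditions, which should be much faster than cleavage of the hindered tertiary benzylic C–N bond or of the C2–O1 bond. Neither stereocentre is involved and the hydrogen-bonded aryl ketone should not be reduced.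

## Compound list

1 | 2,4,6-trihydroxybenzaldehyde | O=Cc1c(O)cc(O)cc1O | starting material
2 | 2,6-dihydroxy-4-(methoxymethoxy)benzaldehyde | O=Cc1c(O)cc(OCOC)cc1O | intermediate
3 | 2,6-bis(benzyloxy)-4-(methoxymethoxy)benzaldehyde | O=Cc1c(OCc2ccccc2)cc(OCOC)cc1OCc1ccccc1 | intermediate
4 | (R)-2-methylpropane-2-sulfinamide | CC(C)(C)[S@@](=O)N | starting material
5 | (R,E)-N-[2,6-bis(benzyloxy)-4-(methoxymethoxy)benzylidene]-2-methylpropane-2-sulfinamide | CC(C)(C)[S@@](=O)/N=C/c1c(OCc2ccccc2)cc(OCOC)cc1OCc1ccccc1 | intermediate
6 | 1-bromo-4-chlorobutane | ClCCCCBr | starting material
7 | 4-chlorobutylmagnesium bromide | ClCCCC[Mg]Br | intermediate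
8 | (R)-N-[(1S)-1-[2,6-bis(benzyloxy)-4-(methoxymethoxy)phenyl]-5-chloropentyl]-2-methylpropane-2-sulfinamide (present as its N-bromomagnesium salt, drawn neutral, not isolated) | CC(C)(C)[S@@](=O)N[C@@H](CCCCCl)c1c(OCc2ccccc2)cc(OCOC)cc1OCc1ccccc1 | intermediate
9 | (2S)-2-[2,6-bis(benzyloxy)-4-(methoxymethoxy)phenyl]-1-[(R)-tert-butylsulfinyl]piperidine | CC(C)(C)[S@@](=O)N1CCCC[C@H]1c1c(OCc2ccccc2)cc(OCOC)cc1OCc1ccccc1 | intermediate
10 | 3,5-bis(benzyloxy)-4-[(2S)-piperidin-2-yl]phenol | N1CCCC[C@H]1c1c(OCc2ccccc2)cc(O)cc1OCc1ccccc1 | intermediate
11 | 3,5-bis(benzyloxy)-4-[(2S)-1-methylpiperidin-2-yl]phenol | CN1CCCC[C@H]1c1c(OCc2ccccc2)cc(O)cc1OCc1ccccc1 | intermediate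
12 | 3,5-bis(benzyloxy)-4-[(2S)-1-methylpiperidin-2-yl]phenyl acetate (not isolated) | CN1CCCC[C@H]1c1c(OCc2ccccc2)cc(OC(C)=O)cc1OCc1ccccc1 | intermediate
13 | difluoroboron chelate of 14, boron bridging the phenol oxygen and the ketone oxygen (not isolated) | CN1CCCC[C@H]1c1c(OCc2ccccc2)cc2O[B-](F)(F)[O+]=C(C)c2c1OCc1ccccc1 | intermediate
14 | 1-[2,4-bis(benzyloxy)-6-hydroxy-3-[(2S)-1-methylpiperidin-2-yl]phenyl]ethan-1-one | CN1CCCC[C@H]1c1c(OCc2ccccc2)cc(O)c(C(C)=O)c1OCc1ccccc1 | intermediate
15 | (E)-1-[2,4-bis(benzyloxy)-6-hydroxy-3-[(2S)-1-methylpiperidin-2-yl]phenyl]-3-(dimethylamino)prop-2-en-1-one (not isolated) | CN1CCCC[C@H]1c1c(OCc2ccccc2)cc(O)c(C(=O)/C=C/N(C)C)c1OCc1ccccc1 | intermediate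
16 | 5,7-bis(benzyloxy)-6-[(2S)-1-methylpiperidin-2-yl]-4H-chromen-4-one | CN1CCCC[C@H]1c1c(OCc2ccccc2)cc2occc(=O)c2c1OCc1ccccc1 | intermediate
17 | [4-(benzyloxy)phenyl]boronic acid | OB(O)c1ccc(OCc2ccccc2)cc1 | starting material
18 | (2S)-5,7-bis(benzyloxy)-2-[4-(benzyloxy)phenyl]-6-[(2S)-1-methylpiperidin-2-yl]-2,3-dihydro-4H-chromen-4-one | CN1CCCC[C@H]1c1c(OCc2ccccc2)cc2c(c1OCc1ccccc1)C(=O)C[C@@H](c1ccc(OCc3ccccc3)cc1)O2 | intermediate
19 | (2S)-5,7-dihydroxy-2-(4-hydroxyphenyl)-6-[(2S)-1-methylpiperidin-2-yl]-2,3-dihydro-4H-chromen-4-one | CN1CCCC[C@H]1c1c(O)cc2c(c1O)C(=O)C[C@@H](c1ccc(O)cc1)O2 | target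

## Step count and least certain steps

Total: 11 steps. Longest linear sequence: 10 steps (1, 2, 3, 5, 6, 7, 8, 9, 10, 11); step 4 is a one-step side branch that supplies 7.

Step 5 (key step). The most likely failure is poor or reversed facial selectivity, because the two ortho benzyloxy oxygens can hold magnesium in competition with the sulfinyl oxygen. Slow addition to the donor-deactivated imine and stalling of the ring closure at the magnesium amide stage are also possible; in the latter case 8 would simply be isolated and closed with NaH in DMF. The fallback changes the approach to an allyl transfer that does not depend on magnesium chelation, followed by ring closure through metathesis. It sets out from 5. Allyl bromide and indium powder in THF at 60 °C should give the homoallylic sulfinamide (R)-N-[(1S)-1-aryl-but-3-en-1-yl]-2-methylpropane-2-sulfinamide F1 by Si-face delivery through an indium-bound chair. N-allylation with NaH and allyl bromide in DMF would give the diene F2. Ring-closing metathesis with the second-generation Grubbs catalyst RuCl2(=CHPh)(PCy3)(H2IMes) in CH2Cl2 at 40 °C would give the N-sulfinyl 2-aryl-1,2,3,6-tetrahydropyridine F3. Diimide, generated from 2-nitrobenzenesulfonyl hydrazide and Et3N, would saturate the ring alkene without touching benzyl ethers or sulfur and return to the route at 9.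

Step 8. The most likely failure is Lewis-acid-promoted loss or oxygen-to-carbon migration of a benzyl group, or partial epimerisation through reversible C2(pip)–N heterolysis while the amine is held as an acid adduct. The fallback introduces the acetyl group before any acid is used, by directed ortho-metalation. It sets out from 9. n-BuLi in THF at −20 to 0 °C should remove the ring hydrogen between the acetal oxygen and a benzyloxy group, and N-methoxy-N-methylacetamide would give the acetylated N-sulfinyl piperidine F6. HCl in MeOH at 0 °C to rt would give the secondary amino ketone 1-[2,4-bis(benzyloxy)-6-hydroxy-3-[(2S)-piperidin-2-yl]phenyl]ethan-1-one F7. Reductive methylation with CH2O and NaBH(OAc)3 returns to the route at 14. The step count is unchanged.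

Step 10. The most likely failure is slow insertion into the electron-rich 5,7-dialkoxychromone, inhibition of the catalyst by the amine, or an insufficient facial preference. The fallback builds ring C by carbon–oxygen bond formation. It sets out from 14. Claisen–Schmidt condensation with 4-(benzyloxy)benzaldehyde (KOH, EtOH, rt) should give the chalcone (E)-1-[2,4-bis(benzyloxy)-6-hydroxy-3-[(2S)-1-methylpiperidin-2-yl]phenyl]-3-[4-(benzyloxy)phenyl]prop-2-en-1-one F8. Intramolecular oxa-Michael addition of the only free phenol under a cinchona-derived bifunctional thiourea, choosing the quinine or quinidine series that favours 2S, would follow. The minor C2 epimer is a diastereomer and would be removed by chromatography, returning to the route at 18.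

Step 11. The most likely failure is over-reduction: hydrogenolysis of C2(pip)–N or C2–O1, or amine-assisted opening to the chalcone followed by saturation of its alkene. The fallback replaces reductive cleavage by Lewis-acid debenzylation with a cation trap: BCl3 and pentamethylbenzene in CH2Cl2 at −78 °C, then MeOH quench. It sets out from 18 and arrives directly at 19; it makes no new compound (F0).

Step 6. The most likely failure is partial epimerisation at C2(pip) during the longer acid contact that the acetal needs, or incomplete acetal cleavage. The fallback separates the two unmasking events and removes the acetal without protic acid. It sets out from 9. HCl (2 equiv) in MeOH at 0 °C for a short time would remove only the sulfinyl group to give (2S)-2-[2,6-bis(benzyloxy)-4-(methoxymethoxy)phenyl]piperidine F4. Reductive methylation (CH2O, NaBH(OAc)3) would give the N-methyl acetal F5, with no free phenol present. Me3SiOTf and 2,2'-bipyridyl in CH2Cl2 at 0 °C, then water, would release the phenol and return to the route at 11.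

## Further compounds

F1 | step 5 | (R)-N-[(1S)-1-[2,6-bis(benzyloxy)-4-(methoxymethoxy)phenyl]but-3-en-1-yl]-2-methylpropane-2-sulfinamide | CC(C)(C)[S@@](=O)N[C@@H](CC=C)c1c(OCc2ccccc2)cc(OCOC)cc1OCc1ccccc1
F2 | step 5 | (R)-N-allyl-N-[(1S)-1-[2,6-bis(benzyloxy)-4-(methoxymethoxy)phenyl]but-3-en-1-yl]-2-methylpropane-2-sulfinamide | CC(C)(C)[S@@](=O)N(CC=C)[C@@H](CC=C)c1c(OCc2ccccc2)cc(OCOC)cc1OCc1ccccc1
F3 | step 5 | (2S)-2-[2,6-bis(benzyloxy)-4-(methoxymethoxy)phenyl]-1-[(R)-tert-butylsulfinyl]-1,2,3,6-tetrahydropyridine | CC(C)(C)[S@@](=O)N1CC=CC[C@H]1c1c(OCc2ccccc2)cc(OCOC)cc1OCc1ccccc1
F4 | step 6 | (2S)-2-[2,6-bis(benzyloxy)-4-(methoxymethoxy)phenyl]piperidine | N1CCCC[C@H]1c1c(OCc2ccccc2)cc(OCOC)cc1OCc1ccccc1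
F5 | step 6 | (2S)-2-[2,6-bis(benzyloxy)-4-(methoxymethoxy)phenyl]-1-methylpiperidine | CN1CCCC[C@H]1c1c(OCc2ccccc2)cc(OCOC)cc1OCc1ccccc1
F6 | step 8 | 1-[2,4-bis(benzyloxy)-3-[(2S)-1-[(R)-tert-butylsulfinyl]piperidin-2-yl]-6-(methoxymethoxy)phenyl]ethan-1-one | CC(C)(C)[S@@](=O)N1CCCC[C@H]1c1c(OCc2ccccc2)cc(OCOC)c(C(C)=O)c1OCc1ccccc1
F7 | step 8 | 1-[2,4-bis(benzyloxy)-6-hydroxy-3-[(2S)-piperidin-2-yl]phenyl]ethan-1-one | N1CCCC[C@H]1c1c(OCc2ccccc2)cc(O)c(C(C)=O)c1OCc1ccccc1
F8 | step 10 | (E)-1-[2,4-bis(benzyloxy)-6-hydroxy-3-[(2S)-1-methylpiperidin-2-yl]phenyl]-3-[4-(benzyloxy)phenyl]prop-2-en-1-one | CN1CCCC[C@H]1c1c(OCc2ccccc2)cc(O)c(C(=O)/C=C/c2ccc(OCc3ccccc3)cc2)c1OCc1ccccc1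
F0 | step 11 | none | none
A1 | alternative 1 | tert-butyl (2S)-2-[2,6-bis(benzyloxy)-4-(trifluoromethylsulfonyloxy)-3-(trimethylsilyl)phenyl]piperidine-1-carboxylate | CC(C)(C)OC(=O)N1CCCC[C@H]1c1c(OCc2ccccc2)cc(OS(=O)(=O)C(F)(F)F)c([Si](C)(C)C)c1OCc1ccccc1
A2 | alternative 1 | (E)-3-[4-(benzyloxy)phenyl]prop-2-enoic acid | OC(=O)/C=C/c1ccc(OCc2ccccc2)cc1
A3 | alternative 1 | (E)-2'-hydroxy-4,4',6'-tris(benzyloxy)-5'-[(2S)-1-(tert-butoxycarbonyl)piperidin-2-yl]chalcone | CC(C)(C)OC(=O)N1CCCC[C@H]1c1c(OCc2ccccc2)cc(O)c(C(=O)/C=C/c2ccc(OCc3ccccc3)cc2)c1OCc1ccccc1
A4 | alternative 2 | 3-(benzyloxy)cyclobut-2-en-1-one | O=C1C=C(OCc2ccccc2)C1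
A5 | alternative 2 | tert-butyl (2S)-2-[(triisopropylsilyloxy)ethynyl]piperidine-1-carboxylate | CC(C)(C)OC(=O)N1CCCC[C@H]1C#CO[Si](C(C)C)(C(C)C)C(C)C
A6 | alternative 2 | tert-butyl (2S)-2-[4-(benzyloxy)-2-hydroxy-6-(triisopropylsilyloxy)phenyl]piperidine-1-carboxylate | CC(C)(C)OC(=O)N1CCCC[C@H]1c1c(O)cc(OCc2ccccc2)cc1O[Si](C(C)C)(C(C)C)C(C)C
A7 | alternative 3 | methyl N-[(E)-5-[4-(benzyloxy)-2,6-dihydroxyphenyl]pent-4-en-1-yl]carbamate | COC(=O)NCCC/C=C/c1c(O)cc(OCc2ccccc2)cc1O
A8 | alternative 3 | methyl (2S)-2-[4-(benzyloxy)-2,6-dihydroxyphenyl]piperidine-1-carboxylate | COC(=O)N1CCCC[C@H]1c1c(O)cc(OCc2ccccc2)cc1O
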